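**Remark (assumptions):** Ring A is the 3-methoxyphenyl ring, ring B the central phenol ring, ring C the para-disubstituted ring and ring D the 3-hydroxyphenyl ring. Compounds 1, 2, 6 and 12 are taken as commercially available. The Wittig alkene is carried on as an E/Z mixture because the double bond is saturated in the next step.

## Retrosynthetic overview

- The route rests on the two-carbon bridge between ring A and ring B: the bridge carbon on C1 of ring A is flanked by the ring B benzylic CH2 and an aryl carbon, so at the ketone oxidation level it is the union of a ring B benzylic chloride, carbon monoxide and a ring A arylboronic acid.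
- The ketone oxygen and both O-benzyl groups are removed together in a final hydrogenolysis, so the carbonyl linchpin costs no separate step.
- The ring B–O–ring C diaryl ether comes from a copper-catalysed Ullmann coupling of a ring C aryl bromide with a ring B phenol aldehyde; the aldehyde is then taken to the benzylic chloride.
- The ring C–ring D bridge comes from a Wittig olefination followed by diimide reduction, which spares the aryl bromide and the benzyl ether.
- No ring is formed; all four benzene rings are purchased.

Key step: step 6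

## Route

**Step 1**
Reactants: 1 (4-bromobenzyl)triphenylphosphonium bromide; 2 3-(benzyloxy)benzaldehyde
Product: 4 1-(benzyloxy)-3-[2-(4-bromophenyl)ethenyl]benzene (E/Z mixture), via phosphonium ylide 3 (not isolated)
Conditions: KOtBu, THF, 0 °C to rt
Reagents that add atoms: none
Why: Wittig olefination of a non-enolisable aryl aldehyde by a semi-stabilised benzylic ylide is reliable, and the alkene geometry is irrelevant because the double bond is reduced next.

**Step 2**
Reactants: 4 1-(benzyloxy)-3-[2-(4-bromophenyl)ethenyl]benzene (E/Z mixture)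
Product: 5 1-(benzyloxy)-3-[2-(4-bromophenyl)ethyl]benzene
Conditions: TsNHNH2 (excess, in portions), NaOAc, THF/H2O, reflux
Reagents that add atoms: none
Why: Diimide reduction (diimide generated from tosylhydrazide) transfers two hydrogens to the C=C bond through a concerted cyclic transition state and leaves the aryl bromide and the benzyl ether untouched, which catalytic hydrogenation would not.

**Step 3**
Reactants: 5 1-(benzyloxy)-3-[2-(4-bromophenyl)ethyl]benzene; 6 4-(benzyloxy)-3-hydroxybenzaldehyde
Product: 7 4-(benzyloxy)-3-{4-[2-(3-benzyloxyphenyl)ethyl]phenoxy}benzaldehyde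
Conditions: CuI (10 mol %), N,N-dimethylglycine hydrochloride (30 mol %), Cs2CO3, 1,4-dioxane, 100 °C
Reagents that add atoms: none
Why: Ligand-accelerated Ullmann diaryl ether synthesis couples the caesium phenoxide with the aryl bromide at a monovalent copper centre; the aldehyde has no α-hydrogen and the benzyl ethers are inert under these conditions.

**Step 4**
Reactants: 7 4-(benzyloxy)-3-{4-[2-(3-benzyloxyphenyl)ethyl]phenoxy}benzaldehyde
Product: 8 [4-(benzyloxy)-3-{4-[2-(3-benzyloxyphenyl)ethyl]phenoxy}phenyl]methanol
Conditions: NaBH4, MeOH/THF, 0 °C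
Reagents that add atoms: none
Why: Borohydride reduction of an aryl aldehyde to the benzylic alcohol is chemoselective in the presence of aryl and benzyl ethers.

**Step 5**
Reactants: 8 [4-(benzyloxy)-3-{4-[2-(3-benzyloxyphenyl)ethyl]phenoxy}phenyl]methanol
Product: 10 1-(benzyloxy)-4-(chloromethyl)-2-{4-[2-(3-benzyloxyphenyl)ethyl]phenoxy}benzene, via benzylic chlorosulfite 9 (not isolated)
Conditions: SOCl2, CH2Cl2, 0 °C to rt; volatiles removed, crude chloride used at once
Reagents that add atoms: thionyl chloride, O=S(Cl)Cl
Why: Deoxychlorination with thionyl chloride proceeds through the chlorosulfite, which collapses readily at this para-oxygenated benzylic carbon with loss of sulfur dioxide; the benzyl aryl ethers tolerate the hydrogen chloride formed at room temperature.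

**Step 6**
Reactants: 10 1-(benzyloxy)-4-(chloromethyl)-2-{4-[2-(3-benzyloxyphenyl)ethyl]phenoxy}benzene; 11 carbon monoxide; 12 3-methoxyphenylboronic acid
Product: 13 2-[4-(benzyloxy)-3-{4-[2-(3-benzyloxyphenyl)ethyl]phenoxy}phenyl]-1-(3-methoxyphenyl)ethan-1-one
Conditions: Pd(OAc)2 (2 mol %), PCy3 (4 mol %), K3PO4·H2O, toluene, CO (10 bar), 80 °C
Reagents that add atoms: none
Why: Zerovalent palladium, formed in situ from Pd(OAc)2 and PCy3, adds oxidatively to the benzylic C–Cl bond, carbon monoxide inserts into the benzyl–palladium bond to give a divalent arylacetyl palladium species, and transmetalation with the phosphate-activated boronate followed by reductive elimination forms the CH2–C(=O) and C(=O)–C1(ring A) bonds. The closest known reaction type is the palladium-catalysed carbonylative Suzuki–Miyaura coupling of benzyl chlorides with arylboronic acids to 1,2-diarylethanones. No ring is closed and no stereocentre is created. The step needs chemoselectivity for carbonylative over direct coupling to the diarylmethane, and the carbon monoxide pressure together with the bulky, electron-rich trialkylphosphine should make insertion into the sp3 benzyl–palladium bond faster than transmetalation. The substrate helps: the benzylpalladium intermediate has no β-hydrogen, the para-oxygenated benzylic chloride is a reactive electrophile, and it is the only carbon–halogen bond left because the aryl bromide was consumed in step 3. The mild phosphate base in toluene limits solvolysis of the chloride and benzylation of the acidic CH2 of the product.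

**Step 7**
Reactants: 13 2-[4-(benzyloxy)-3-{4-[2-(3-benzyloxyphenyl)ethyl]phenoxy}phenyl]-1-(3-methoxyphenyl)ethan-1-one
Product: 16 2-{4-[2-(3-hydroxyphenyl)ethyl]phenoxy}-4-[2-(3-methoxyphenyl)ethyl]phenol, via diphenol ketone 14 (not isolated), via diphenol carbinol 15 (not isolated)
Conditions: H2 (4 bar), 10% Pd/C, AcOH, cat. HClO4, 40 °C
Reagents that add atoms: none
Why: Catalytic hydrogenolysis cleaves both benzyl aryl ethers, and in acidic medium the aryl ketone is reduced to the benzylic carbinol, whose C–O bond is hydrogenolysed to CH2; the diaryl ether, the methyl ether and the arene rings should survive these mild conditions.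

## Compound list

1 | (4-bromobenzyl)triphenylphosphonium bromide | Brc1ccc(C[P+](c2ccccc2)(c2ccccc2)c2ccccc2)cc1.[Br-] | starting material
2 | 3-(benzyloxy)benzaldehyde | O=Cc1cccc(OCc2ccccc2)c1 | starting material
3 | (4-bromobenzylidene)triphenylphosphorane (ylide) | Brc1ccc(C=P(c2ccccc2)(c2ccccc2)c2ccccc2)cc1 | intermediate
4 | 1-(benzyloxy)-3-[2-(4-bromophenyl)ethenyl]benzene (E/Z mixture) | Brc1ccc(C=Cc2cccc(OCc3ccccc3)c2)cc1 | intermediate
5 | 1-(benzyloxy)-3-[2-(4-bromophenyl)ethyl]benzene | Brc1ccc(CCc2cccc(OCc3ccccc3)c2)cc1 | intermediate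
6 | 4-(benzyloxy)-3-hydroxybenzaldehyde | O=Cc1ccc(OCc2ccccc2)c(O)c1 | starting material
7 | 4-(benzyloxy)-3-{4-[2-(3-benzyloxyphenyl)ethyl]phenoxy}benzaldehyde | O=Cc1ccc(OCc2ccccc2)c(Oc2ccc(CCc3cccc(OCc4ccccc4)c3)cc2)c1 | intermediate
8 | [4-(benzyloxy)-3-{4-[2-(3-benzyloxyphenyl)ethyl]phenoxy}phenyl]methanol | OCc1ccc(OCc2ccccc2)c(Oc2ccc(CCc3cccc(OCc4ccccc4)c3)cc2)c1 | intermediate
9 | chlorosulfite ester of alcohol 8 | O=S(Cl)OCc1ccc(OCc2ccccc2)c(Oc2ccc(CCc3cccc(OCc4ccccc4)c3)cc2)c1 | intermediate
10 | 1-(benzyloxy)-4-(chloromethyl)-2-{4-[2-(3-benzyloxyphenyl)ethyl]phenoxy}benzene | ClCc1ccc(OCc2ccccc2)c(Oc2ccc(CCc3cccc(OCc4ccccc4)c3)cc2)c1 | intermediate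
11 | carbon monoxide | [C-]#[O+] | starting material
12 | 3-methoxyphenylboronic acid | COc1cccc(B(O)O)c1 | starting material
13 | 2-[4-(benzyloxy)-3-{4-[2-(3-benzyloxyphenyl)ethyl]phenoxy}phenyl]-1-(3-methoxyphenyl)ethan-1-one | COc1cccc(C(=O)Cc2ccc(OCc3ccccc3)c(Oc3ccc(CCc4cccc(OCc5ccccc5)c4)cc3)c2)c1 | intermediate
14 | 2-[4-hydroxy-3-{4-[2-(3-hydroxyphenyl)ethyl]phenoxy}phenyl]-1-(3-methoxyphenyl)ethan-1-one | COc1cccc(C(=O)Cc2ccc(O)c(Oc3ccc(CCc4cccc(O)c4)cc3)c2)c1 | intermediate
15 | 4-[2-hydroxy-2-(3-methoxyphenyl)ethyl]-2-{4-[2-(3-hydroxyphenyl)ethyl]phenoxy}phenol (racemic) | COc1cccc(C(O)Cc2ccc(O)c(Oc3ccc(CCc4cccc(O)c4)cc3)c2)c1 | intermediate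
16 | 2-{4-[2-(3-hydroxyphenyl)ethyl]phenoxy}-4-[2-(3-methoxyphenyl)ethyl]phenol | COc1cccc(CCc2ccc(O)c(Oc3ccc(CCc4cccc(O)c4)cc3)c2)c1 | target

## Summary and risk assessment

Total step count: 7.
Longest linear sequence: 7 steps (from 1 and 2 to 16).

The three steps most likely to fail:

1. **Step 6 (carbonylative coupling).** The failure modes are direct, non-carbonylative coupling to the diarylmethane, solvolysis of the electron-rich benzylic chloride before oxidative addition, and benzylation of the product ketone at its acidic CH2. The fallback sets out from benzylic chloride 10 and replaces carbon monoxide and the boronic acid by an acid chloride. Zinc insertion (Zn dust, LiCl, THF, rt) should give the benzylic zinc chloride F1. F1 would then be acylated with 3-methoxybenzoyl chloride under Pd(PPh3)4 catalysis (THF, 0 °C to rt) in a Negishi-type acylation. The fallback comes back to the route at ketone 13.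

2. **Step 3 (Ullmann etherification).** The failure modes are sluggish C–O bond formation between the ortho-alkoxy phenol and the electron-neutral aryl bromide, hydrodebromination, and degradation of the aldehyde under hot basic conditions. The fallback sets out from aryl bromide 5 and turns the coupling into an oxidative one at room temperature. Bromine–lithium exchange (n-BuLi, THF, −78 °C), trapping with B(OiPr)3 and work-up with aqueous HCl should give {4-[2-(3-benzyloxyphenyl)ethyl]phenyl}boronic acid F2. F2 would then undergo Chan–Lam–Evans coupling with phenol 6 (Cu(OAc)2, pyridine, 4 Å molecular sieves, CH2Cl2, air, rt). The fallback comes back to the route at aldehyde 7.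

3. **Step 7 (global hydrogenolysis).** The failure modes are stalling at the carbinol stage, because the C–O bond next to the meta-methoxy ring is slow to cleave, and ring saturation if the conditions are forced. The fallback sets out from ketone 13 and removes the oxygen by elimination. NaBH4 reduction (MeOH/THF, 0 °C) should give the racemic carbinol F3. Acid-catalysed dehydration (TsOH·H2O, toluene, reflux, Dean–Stark) should give the (E)-stilbene F4. Neutral hydrogenation of F4 (H2, 10% Pd/C, EtOAc/EtOH, rt) saturates the alkene and cleaves both benzyl ethers. The fallback comes back to the route at target 16.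

## Further compounds

F1 | step 6 | [4-(benzyloxy)-3-{4-[2-(3-benzyloxyphenyl)ethyl]phenoxy}benzyl]zinc chloride | Cl[Zn]Cc1ccc(OCc2ccccc2)c(Oc2ccc(CCc3cccc(OCc4ccccc4)c3)cc2)c1
F2 | step 3 | {4-[2-(3-benzyloxyphenyl)ethyl]phenyl}boronic acid | OB(O)c1ccc(CCc2cccc(OCc3ccccc3)c2)cc1
F3 | step 7 | 2-[4-(benzyloxy)-3-{4-[2-(3-benzyloxyphenyl)ethyl]phenoxy}phenyl]-1-(3-methoxyphenyl)ethan-1-ol (racemic) | COc1cccc(C(O)Cc2ccc(OCc3ccccc3)c(Oc3ccc(CCc4cccc(OCc5ccccc5)c4)cc3)c2)c1
F4 | step 7 | 1-(benzyloxy)-2-{4-[2-(3-benzyloxyphenyl)ethyl]phenoxy}-4-[(E)-2-(3-methoxyphenyl)ethenyl]benzene | COc1cccc(/C=C/c2ccc(OCc3ccccc3)c(Oc3ccc(CCc4cccc(OCc5ccccc5)c4)cc3)c2)c1
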